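**Retrosynthetic overview**
1. Incarvillateine ⇒ double Mitsunobu esterification, with inversion at both C6 centres, of the achiral α‑truxillic diacid with two equivalents of 6‑epi‑incarvilline.
2. α‑Truxillic diacid ⇒ head‑to‑tail solid‑state [2+2] photodimer of ferulic acid. The cyclobutane is made in parallel.
3. 6‑epi‑Incarvilline ⇒ face‑selective hydrogenation, then LiAlH4 (C=O → CHOH, N‑CO2Me → N‑CH3), of a bicyclic enone with its C=C at C4a=C5.
4. Bicyclic enone ⇒ intramolecular Pauson–Khand reaction of a 1,7‑enyne set up the unusual way round: terminal alkyne on the C4 arm, E‑crotyl group on the C1 arm. Piperidine and cyclopentenone close together, and C7a and C7 are set in the same event.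
5. Enyne ⇒ (S)‑Roche ester (C4 stereocentre), crotylamine, methyl chloroformate and one Ohira–Bestmann carbon. Ring order: piperidine + cyclopentenone in one operation, cyclobutane separately.

Assumption: the target is read as (−)‑incarvillateine (achiral Ci α‑truxillate core, two identical (4R,4aS,6R,7S,7aR) amino‑alcohol esters), and (E)‑crotylamine of ≥95 % E purity is bought.

**Step 1**
Reactants: 1 methyl (2S)-3-hydroxy-2-methylpropanoate ((S)-Roche ester); 2 (E)-but-2-en-1-amine (crotylamine)
Product: 5 methyl (2S)-3-[(E)-but-2-en-1-yl(methoxycarbonyl)amino]-2-methylpropanoate, via Roche ester triflate 3 (not isolated), via secondary amine 4 (not isolated)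
Conditions: Tf2O, 2,6-lutidine, CH2Cl2, −78 °C; then 2 (3 equiv), −78 → 0 °C; then ClCO2Me, i-Pr2NEt, 0 °C → rt
Reagents that add atoms: methyl chloroformate, COC(=O)Cl
Why: The primary triflate undergoes SN2 N-alkylation at −78 to 0 °C faster than E1cB loss of triflate, so the chiral-pool stereocentre (future C4) is untouched, and immediate N-acylation (carbamate formation) traps the retro-Michael-prone β-amino ester while installing the carbon that ends as N-CH3.

**Step 2**
Reactants: 5 methyl (2S)-3-[(E)-but-2-en-1-yl(methoxycarbonyl)amino]-2-methylpropanoate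
Product: 7 methyl (E)-but-2-en-1-yl[(2R)-2-methylbut-3-yn-1-yl]carbamate, via β-carbamoyl aldehyde 6 (not isolated)
Conditions: DIBAL-H (1.1 equiv), CH2Cl2, −78 °C; then MeOH, K2CO3, Bestmann–Ohira reagent, −78 °C → rt
Reagents that add atoms: Bestmann–Ohira reagent (dimethyl (1-diazo-2-oxopropyl)phosphonate), CC(=O)C(=[N+]=[N-])P(=O)(OC)OC
Why: Partial ester reduction stops at the aluminium hemiacetal at −78 °C and the aldehyde freed by MeOH is homologated at once by the Ohira–Bestmann modification of the Seyferth–Gilbert reaction, whose K2CO3/MeOH medium is mild enough for α-branched aldehydes to keep their configuration (S to R is only a CIP priority change).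

**Step 3 (key step)**
Reactants: 7 methyl (E)-but-2-en-1-yl[(2R)-2-methylbut-3-yn-1-yl]carbamate
Product: 9 methyl (4R,7S,7aS)-4,7-dimethyl-6-oxo-1,3,4,6,7,7a-hexahydro-2H-cyclopenta[c]pyridine-2-carboxylate, via alkyne hexacarbonyldicobalt complex 8 (not isolated)
Conditions: Co2(CO)8 (1.1 equiv), 1,2-DCE, rt, 2 h; then n-BuSMe (4 equiv), 83 °C; air, filtration through silica
Reagents that add atoms: dicobalt octacarbonyl (delivers the ring C=O), [Co].[Co].[C-]#[O+].[C-]#[O+].[C-]#[O+].[C-]#[O+].[C-]#[O+].[C-]#[O+].[C-]#[O+].[C-]#[O+]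
Why: Intramolecular Pauson–Khand [2+2+1] cycloaddition closes the piperidine and the cyclopentenone in one operation, the chair-like cobaltacycle with the C4 methyl equatorial places H-7a cis to H-4 (sets C7a), suprafacial insertion of the E-alkene makes C7-CH3 trans to the C7a–CH2N bond (sets C7), and this isomer is also the thermodynamically preferred one.

**Step 4**
Reactants: 9 methyl (4R,7S,7aS)-4,7-dimethyl-6-oxo-1,3,4,6,7,7a-hexahydro-2H-cyclopenta[c]pyridine-2-carboxylate
Product: 10 methyl (4R,4aS,7S,7aR)-4,7-dimethyl-6-oxooctahydro-2H-cyclopenta[c]pyridine-2-carboxylate (cis-fused)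
Conditions: H2 (1 atm), 10 % Pd/C, EtOAc, rt
Reagents that add atoms: none
Why: Heterogeneous syn-hydrogenation takes place on the open face of the flat enone that carries H-7a, because C1, N and C3 of the piperidine chair all lie on the other face, so H-4a is delivered cis to H-7a and H-4 and the cis ring fusion (4aS) results.

**Step 5**
Reactants: 10 methyl (4R,4aS,7S,7aR)-4,7-dimethyl-6-oxooctahydro-2H-cyclopenta[c]pyridine-2-carboxylate
Product: 11 (4R,4aS,6S,7S,7aR)-2,4,7-trimethyloctahydro-1H-cyclopenta[c]pyridin-6-ol (6-epi-incarvilline)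
Conditions: LiAlH4 (4 equiv), THF, −78 °C → reflux; Fieser work-up
Reagents that add atoms: none
Why: Hydride reduction with LiAlH4 attacks the cyclopentanone from the convex face of the cis-fused bicycle (the same sense as the known preference of small hydrides for trans-2-methylcyclopentanols), giving the endo 6S alcohol trans to C7-CH3, and at reflux the methyl carbamate is reduced to N-CH3.

**Step 6**
Reactants: 12 (E)-ferulic acid ((E)-3-(4-hydroxy-3-methoxyphenyl)prop-2-enoic acid, 2 equiv)
Product: 13 (1α,2α,3β,4β)-2,4-bis(4-hydroxy-3-methoxyphenyl)cyclobutane-1,3-dicarboxylic acid (4,4′-dihydroxy-3,3′-dimethoxy-α-truxillic acid)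
Conditions: hν (medium-pressure Hg lamp, Pyrex), finely powdered crystals stirred as a suspension in hexane, rt; monomer washed out with Et2O
Reagents that add atoms: none
Why: Topochemical [2+2] photocycloaddition in the crystal, where ferulic acid stacks in centrosymmetric head-to-tail pairs with the C=C bonds within the roughly 4 Å Schmidt distance, can only give the α-truxillic (r-1,c-2,t-3,t-4) dimer, an achiral Ci-symmetric core whose four stereocentres are fixed by the lattice and the E geometry.

**Step 7**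
Reactants: 13 4,4′-dihydroxy-3,3′-dimethoxy-α-truxillic acid (1 equiv); 11 6-epi-incarvilline (2.2 equiv)
Product: 15 (−)-incarvillateine (bis[(4R,4aS,6R,7S,7aR)-2,4,7-trimethyloctahydro-1H-cyclopenta[c]pyridin-6-yl] α-truxillate diester), via truxillic half-ester 14 (not isolated)
Conditions: PPh3 (3 equiv), DIAD (3 equiv), THF, 0 °C → rt
Reagents that add atoms: none
Why: Double Mitsunobu esterification proceeds by SN2 attack of carboxylate on the C6 oxyphosphonium ion from the convex face with clean inversion (6S to 6R), only the carboxylic acids (pKa about 4.5) and not the guaiacol OH groups (pKa about 10) are ionised so the phenols stay free, and since both enantiotopic carboxyls receive the same alcohol a single diester forms.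

**Compound list**
1 | methyl (2S)-3-hydroxy-2-methylpropanoate ((S)-Roche ester) | COC(=O)[C@@H](C)CO | starting material
2 | (E)-but-2-en-1-amine | C/C=C/CN | starting material
3 | methyl (2S)-2-methyl-3-[(trifluoromethylsulfonyl)oxy]propanoate | COC(=O)[C@@H](C)COS(=O)(=O)C(F)(F)F | intermediate
4 | methyl (2S)-3-[(E)-but-2-en-1-ylamino]-2-methylpropanoate | COC(=O)[C@@H](C)CNC/C=C/C | intermediate
5 | methyl (2S)-3-[(E)-but-2-en-1-yl(methoxycarbonyl)amino]-2-methylpropanoate | COC(=O)[C@@H](C)CN(C/C=C/C)C(=O)OC | intermediate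
6 | methyl (E)-but-2-en-1-yl[(2S)-2-methyl-3-oxopropyl]carbamate | O=C[C@@H](C)CN(C/C=C/C)C(=O)OC | intermediate
7 | methyl (E)-but-2-en-1-yl[(2R)-2-methylbut-3-yn-1-yl]carbamate | C#C[C@@H](C)CN(C/C=C/C)C(=O)OC | intermediate
8 | hexacarbonyldicobalt complex of the alkyne of 7 (C2Co2 tetrahedrane, formal drawing) | [CH]12[Co]3(=C=O)(=C=O)(=C=O)[Co]1(=C=O)(=C=O)(=C=O)C23[C@@H](C)CN(C/C=C/C)C(=O)OC | intermediate
9 | methyl (4R,7S,7aS)-4,7-dimethyl-6-oxo-1,3,4,6,7,7a-hexahydro-2H-cyclopenta[c]pyridine-2-carboxylate | O=C1C=C2[C@@H](CN(C(=O)OC)C[C@@H]2C)[C@@H]1C | intermediate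
10 | methyl (4R,4aS,7S,7aR)-4,7-dimethyl-6-oxooctahydro-2H-cyclopenta[c]pyridine-2-carboxylate | O=C1C[C@@H]2[C@@H](CN(C(=O)OC)C[C@@H]2C)[C@@H]1C | intermediate
11 | (4R,4aS,6S,7S,7aR)-2,4,7-trimethyloctahydro-1H-cyclopenta[c]pyridin-6-ol (6-epi-incarvilline) | O[C@H]1C[C@@H]2[C@@H](CN(C)C[C@@H]2C)[C@@H]1C | intermediate
12 | (E)-ferulic acid | COc1cc(/C=C/C(=O)O)ccc1O | starting material
13 | 4,4′-dihydroxy-3,3′-dimethoxy-α-truxillic acid (achiral, Ci) | COc1cc([C@H]2[C@H](C(=O)O)[C@H](c3ccc(O)c(OC)c3)[C@H]2C(=O)O)ccc1O | intermediate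
14 | α-truxillic half-ester of the 6R amino alcohol (one of the two converging diastereomeric half-esters drawn) | COc1cc([C@H]2[C@H](C(=O)O)[C@H](c3ccc(O)c(OC)c3)[C@H]2C(=O)O[C@@H]2C[C@@H]3[C@@H](CN(C)C[C@@H]3C)[C@@H]2C)ccc1O | intermediate
15 | (−)-incarvillateine | COc1cc([C@H]2[C@H](C(=O)O[C@@H]3C[C@@H]4[C@@H](CN(C)C[C@@H]4C)[C@@H]3C)[C@H](c3ccc(O)c(OC)c3)[C@H]2C(=O)O[C@@H]2C[C@@H]3[C@@H](CN(C)C[C@@H]3C)[C@@H]2C)ccc1O | target

**Total step count:** 7. **Longest linear sequence:** 6 (steps 1, 2, 3, 4, 5, 7). Step 6 runs in parallel.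

**Three steps most likely to fail**

Step 3 (Pauson–Khand reaction). An unactivated 1,2-disubstituted alkene in a 1,7-enyne may insert too slowly, leading to decomplexation or alkyne oligomers.
- The fallback sets out from 1 and comes back at 9.
- Steps 1 and 2 are run with allylamine in place of crotylamine. Triflate 3 gives methyl (2S)-3-(allylamino)-2-methylpropanoate F1.
- This amine is carbamoylated in the flask to methyl (2S)-3-[allyl(methoxycarbonyl)amino]-2-methylpropanoate F2.
- DIBAL-H gives methyl allyl[(2S)-2-methyl-3-oxopropyl]carbamate F3, and Ohira–Bestmann homologation gives methyl allyl[(2R)-2-methylbut-3-yn-1-yl]carbamate F4.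
- Its hexacarbonyldicobalt complex F5 closes both rings onto the far more reactive terminal alkene, giving the 7-demethyl enone methyl (4R,7aS)-4-methyl-6-oxo-1,3,4,6,7,7a-hexahydro-2H-cyclopenta[c]pyridine-2-carboxylate F6.
- The missing methyl group is added afterwards by kinetic α′-deprotonation (LDA, THF, −78 °C) and MeI. Alkylation at C7 occurs anti to the C7a–CH2N bond and gives 9.

Step 6 (photodimerisation of unprotected ferulic acid). The packing of the free phenol may give low conversion.
- The fallback sets out from 12 and comes back at 13.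
- The crystal is re-engineered by O-sulfonylation: TsCl in aqueous NaOH/THF gives (E)-3-[3-methoxy-4-(tosyloxy)phenyl]prop-2-enoic acid F7.
- Irradiating its crystals gives the bis-O-tosyl α-truxillic diacid F8.
- KOH in aqueous MeOH at reflux cleaves the aryl sulfonates to give 13.

Step 7 (double Mitsunobu with free phenols). Possible failures are phenol O-alkylation, poor solubility of the tetraprotic diacid, or stalling at the half-ester.
- The fallback sets out from 13 and comes back at 15.
- Ac2O/pyridine followed by aqueous work-up gives 4,4′-diacetoxy-3,3′-dimethoxy-α-truxillic acid F9.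
- Mitsunobu coupling with 11 passes through the diacetylated half-ester F10 to O,O′-diacetylincarvillateine F11.
- K2CO3 in MeOH at 0 °C removes only the aryl acetates and leaves the hindered secondary alkyl esters, giving 15.

**Further compounds**
F1 | step 3 | methyl (2S)-3-(allylamino)-2-methylpropanoate | COC(=O)[C@@H](C)CNCC=C
F2 | step 3 | methyl (2S)-3-[allyl(methoxycarbonyl)amino]-2-methylpropanoate | COC(=O)[C@@H](C)CN(CC=C)C(=O)OC
F3 | step 3 | methyl allyl[(2S)-2-methyl-3-oxopropyl]carbamate | O=C[C@@H](C)CN(CC=C)C(=O)OC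
F4 | step 3 | methyl allyl[(2R)-2-methylbut-3-yn-1-yl]carbamate | C#C[C@@H](C)CN(CC=C)C(=O)OC
F5 | step 3 | hexacarbonyldicobalt complex of the alkyne of F4 | [CH]12[Co]3(=C=O)(=C=O)(=C=O)[Co]1(=C=O)(=C=O)(=C=O)C23[C@@H](C)CN(CC=C)C(=O)OC
F6 | step 3 | methyl (4R,7aS)-4-methyl-6-oxo-1,3,4,6,7,7a-hexahydro-2H-cyclopenta[c]pyridine-2-carboxylate | O=C1C=C2[C@@H](CN(C(=O)OC)C[C@@H]2C)C1
F7 | step 6 | (E)-3-[3-methoxy-4-(tosyloxy)phenyl]prop-2-enoic acid | COc1cc(/C=C/C(=O)O)ccc1OS(=O)(=O)c1ccc(C)cc1
F8 | step 6 | (1α,2α,3β,4β)-2,4-bis[3-methoxy-4-(tosyloxy)phenyl]cyclobutane-1,3-dicarboxylic acid | COc1cc([C@H]2[C@H](C(=O)O)[C@H](c3ccc(OS(=O)(=O)c4ccc(C)cc4)c(OC)c3)[C@H]2C(=O)O)ccc1OS(=O)(=O)c1ccc(C)cc1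
F9 | step 7 | (1α,2α,3β,4β)-2,4-bis(4-acetoxy-3-methoxyphenyl)cyclobutane-1,3-dicarboxylic acid | COc1cc([C@H]2[C@H](C(=O)O)[C@H](c3ccc(OC(C)=O)c(OC)c3)[C@H]2C(=O)O)ccc1OC(C)=O
F10 | step 7 | diacetylated α-truxillic half-ester of the 6R amino alcohol (one of two converging diastereomers drawn) | COc1cc([C@H]2[C@H](C(=O)O)[C@H](c3ccc(OC(C)=O)c(OC)c3)[C@H]2C(=O)O[C@@H]2C[C@@H]3[C@@H](CN(C)C[C@@H]3C)[C@@H]2C)ccc1OC(C)=O
F11 | step 7 | O,O′-diacetylincarvillateine | COc1cc([C@H]2[C@H](C(=O)O[C@@H]3C[C@@H]4[C@@H](CN(C)C[C@@H]4C)[C@@H]3C)[C@H](c3ccc(OC(C)=O)c(OC)c3)[C@H]2C(=O)O[C@@H]2C[C@@H]3[C@@H](CN(C)C[C@@H]3C)[C@@H]2C)ccc1OC(C)=O
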